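(The numbers come from no measurement; the result is computed.)

Slowness is your worry: you guess that so thin a charge of enzyme cannot outrun the uncatalysed route, and you want a quick number for these flasks.

    enzyme ⇌ dormant form (K1 = 0.80, k1 = 0.018 s⁻¹)
    complex ⇌ enzyme + target (K2 = 0.22 M, k2 = 92 s⁻¹)
    substrate → uncatalysed product (k3 = 0.0067 s⁻¹)
    substrate + enzyme ⇌ complex (K4 = 13 M⁻¹, k4 = 81000 M⁻¹ s⁻¹)

| setting | winter | midnight | summer | dawn |
|---|---|---|---|---|
| substrate | 0.10 M | 0.10 M | 0.10 M | 0.10 M (fed, over 1.50 min) |
| enzyme | 0.054 mol% | 0.054 mol% | 0.054 mol% | 0.054 mol% |
| remark | one stirred flow tank at steady state, fed with the mixture as stated, mean residence time 3.0 min | everything together in a closed stirred flask, run for 3.0 min | a tube with plug flow, the mixed feed as stated, residence time 3.0 min | all but substrate at the start; substrate goes in evenly over 1.50 min, the run ends at 3.0 min |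
| time |  | 3.0 min | 3.0 min | 3.0 min |

- the stated concentrations are those of everything mixed, before any reaction; amounts are the same in each set-up
- the feed brings no volume worth counting
- run time (midnight): 3.0 min

* the set-up with the highest amount of target at the outlet or at the end, in percent of the substrate put in ("none" if the first two lie within 2 percentage points) (winter / midnight / summer / dawn / none)
* amount of target at the outlet or at the end, in percent of the substrate put in, winter
* amount of target at the outlet or at the end, in percent of the substrate put in, midnight
* amount of target at the outlet or at the end, in percent of the substrate put in, summer
* amount of target at the outlet or at the end, in percent of the substrate put in, dawn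

I count turnovers. I treat the complex as short-lived and split the enzyme between free and dormant at their balance, a liberty at the start of midnight, when the equilibrium constant of binding times [substrate] stands at 1.3. Free enzyme then gives substrate a pseudo-first-order constant of 2.12 min⁻¹, which is faster than the 0.4 min⁻¹ of the uncatalysed route. Over 3.0 min that makes 6.36 passes against 1.20. But the passage runs backwards too, since [target]/[substrate] balances at 2.86. So my reckoning has a fast stage toward that balance and then a slower one, set by the bleed constant 0.0940 min⁻¹, the rate constant at which target drains back through substrate into uncatalysed product, slower than the forward constant. In this reckoning, target after the fast stage is 68.9% of the charge times the exponential of minus the bleed constant times the time.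

Midnight and summer share one history, so I get 52.0% and 52.0%. Dawn's substrate enters on average halfway through the feed and so spends 2.25 min in the flask, which gives 55.8%. A balance on the winter tank with the same constants gives 47.2%. I commit to dawn.

The forecast names dawn, with 46.5% for winter, 51.7% for midnight and summer, and 55.4% for dawn, on the ground that with dosing “less is lost to the uncatalysed route”.

The simulation gives dawn: winter 46.6%, midnight 51.6%, summer 51.6%, dawn 55.3%, so dawn leads midnight by 3.7 percentage points against a margin of 2 points. At 3.00 min dawn holds less uncatalysed product than midnight, 27.7% against 32.8%. The bleed constant carries midnight's 58.5% of target at 1.50 min forward to 50.8% at 3.00 min, where the reading is 51.6%.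

Now read the dawn flask at 8.0 min: the bleed constant takes its 55.3% down to 34.6%. The simulation gives 34.8%, and uncatalysed product then holds the most, at 54.6%.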